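Feature: the core is numbered as bicyclo[3.2.1]oct-3-ene-2,8-dione (C1 CH bridgehead, C2=O, C3–OMe, C4H=, C5 allyl bridgehead, C6–Me, C7–Ar, C8=O). Its bridge C2–C3–C4 is an enone with a heteroatom on the α-carbon C3, which is what a halocarbene carbon leaves when inserted into the C=C of a silyl enol ether. Removing C3 shrinks the six-membered ring C1–C2–C3–C4–C5–C8 to the five-membered ring of a norbornene.
Kadsurenin D ⇒ its C8 dimethyl ketal ⇒ (C3 OMe ⇒ Br) the 3-bromo enone ⇒ a 7,7-dimethoxynorbornenyl silyl enol ether + :CBr2 from CHBr3.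
Norbornene (endo CH3 ⇐ CH2OMs ⇐ CH2OH ⇐ endo N-acyl) ⇒ auxiliary-controlled Diels–Alder reaction of 1-allyl-3-silyloxy-5,5-dimethoxycyclopentadiene with the (S)-4-benzyloxazolidinone imide of (E)-3,4-dimethoxycinnamic acid. This step sets all four stereocentres.
Diene ⇒ 3-allyl-4,4-dimethoxycyclopent-2-enone ⇒ mono-ketal of cyclopent-4-ene-1,3-dione + allylcopper, followed by re-oxidation.
Ring order: five-membered carbocycle (bought) → second ring by [4+2] (bicyclo[2.2.1]) → 5→6 enlargement (bicyclo[3.2.1]).

Key step: step 10

Remark on the chemistry: the enol ether is carried as its tert-butyldimethylsilyl derivative because it must survive three steps between the cycloaddition and the carbene step. The sense of induction in step 6 is assigned from the chelated s-cis model of N-enoyl oxazolidinones. Norbornenes are numbered C1 (allyl bridgehead), C2H=C3(OSi), C4 (H bridgehead), C5 (aryl), C6 (acyl/methyl), C7 (ketal).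

Step 1
Reactants: 1 cyclopent-4-ene-1,3-dione
Product: 2 4,4-dimethoxycyclopent-2-en-1-one
Conditions: HC(OMe)3 (1.2 equiv), p-TsOH·H2O (cat.), MeOH, 0 °C → rt; Et3N quench
Reagents that add atoms: trimethyl orthoformate, COC(OC)OC
Why: Acid-catalysed ketalisation with an orthoester as water scavenger should stop at the mono-ketal, because the first ketalisation turns the doubly activated ene-dione into an ordinary and much less electrophilic enone; no stereocentre is formed.

Step 2
Reactants: 2 4,4-dimethoxycyclopent-2-en-1-one; 3 allylmagnesium bromide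
Product: 4 (±)-[(3-allyl-4,4-dimethoxycyclopent-1-en-1-yl)oxy]trimethylsilane
Conditions: 3 (1.5 equiv), CuBr·SMe2 (1.5 equiv), LiCl, THF, −78 °C; TMSCl (3 equiv), then 2, −78 °C; Et3N, cold aq NaHCO3
Reagents that add atoms: allylmagnesium bromide, C=CC[Mg]Br; chlorotrimethylsilane, C[Si](C)(C)Cl
Why: TMSCl-accelerated conjugate addition of a preformed allylcopper reagent places the allyl group on the β-carbon and traps the enolate regiospecifically, without the strong Lewis acid of a Hosomi–Sakurai reaction, which would allylate the neighbouring ketal; the new centre is racemic and is erased in step 3.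

Step 3
Reactants: 4 (±)-[(3-allyl-4,4-dimethoxycyclopent-1-en-1-yl)oxy]trimethylsilane
Product: 5 3-allyl-4,4-dimethoxycyclopent-2-en-1-one
Conditions: Pd(OAc)2 (1.05 equiv), MeCN, rt
Reagents that add atoms: none
Why: In this Saegusa–Ito oxidation the C2-palladium enolate has a β-hydrogen only at C3, so the enone should be restored with the allyl group on the β-carbon and the racemic centre removed.

Step 4
Reactants: 5 3-allyl-4,4-dimethoxycyclopent-2-en-1-one
Product: 7 tert-butyl[(4-allyl-3,3-dimethoxycyclopenta-1,4-dien-1-yl)oxy]dimethylsilane (= 1-allyl-3-TBSO-5,5-dimethoxycyclopenta-1,3-diene), via lithium dienolate 6 (not isolated)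
Conditions: LDA (1.1 equiv), THF, −78 °C; TBSOTf (1.1 equiv), −78 °C; Et3N, pentane/aq NaHCO3; kept cold and used at once
Reagents that add atoms: tert-butyldimethylsilyl triflate, CC(C)(C)[Si](C)(C)OS(=O)(=O)C(F)(F)F; lithium diisopropylamide, [Li+].CC(C)[N-]C(C)C (its lithium stays only in intermediate 6)
Why: Kinetic α′-deprotonation of an enone followed by O-silylation gives the cross-conjugated 2-silyloxy diene rather than the γ-deprotonated isomer; the diene cannot scramble by 1,5-H shift because its sp3 carbon is quaternary, and loss of methoxide is held back because it would give an antiaromatic cyclopentadienone.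

Step 5
Reactants: 8 (E)-3,4-dimethoxycinnamic acid; 9 (S)-4-benzyl-1,3-oxazolidin-2-one
Product: 11 (S)-4-benzyl-3-[(E)-3-(3,4-dimethoxyphenyl)prop-2-enoyl]-1,3-oxazolidin-2-one, via mixed pivalic anhydride 10 (not isolated)
Conditions: PivCl, Et3N, THF, −20 °C; then 9, LiCl, −20 °C → rt
Reagents that add atoms: pivaloyl chloride, CC(C)(C)C(=O)Cl (its acyl group stays only in intermediate 10)
Why: N-acylation of the oxazolidinone through the mixed anhydride with LiCl/Et3N needs no strong base and keeps the E-alkene; the stereocentre is that of the commercial auxiliary.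

Step 6
Reactants: 7 tert-butyl[(4-allyl-3,3-dimethoxycyclopenta-1,4-dien-1-yl)oxy]dimethylsilane; 11 (S)-4-benzyl-3-[(E)-3-(3,4-dimethoxyphenyl)prop-2-enoyl]-1,3-oxazolidin-2-one
Product: 12 (S)-4-benzyl-3-{[1-allyl-3-(tert-butyldimethylsilyloxy)-5-exo-(3,4-dimethoxyphenyl)-7,7-dimethoxybicyclo[2.2.1]hept-2-en-6-endo-yl]carbonyl}-1,3-oxazolidin-2-one
Conditions: 11, Et2AlCl (1.4 equiv), CH2Cl2, −78 °C; 7 (1.5 equiv), −78 → −30 °C; aq NaHCO3/Rochelle salt
Reagents that add atoms: none
Why: In this Evans auxiliary-controlled Diels–Alder reaction the aluminium chelate of both imide carbonyls locks the s-cis enoyl conformer so that the diene adds opposite to the benzyl group, the enol-ether terminus bonds to the aryl-bearing β-carbon (acyl "para" to OTBS and "ortho" to allyl), and the bulky chelated acyl group goes endo, away from the C7 methoxy groups, with the flat aryl exo, which sets C1, C4, C5 and C6 together.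

Step 7
Reactants: 12 the Diels–Alder imide
Product: 13 [1-allyl-3-(tert-butyldimethylsilyloxy)-5-exo-(3,4-dimethoxyphenyl)-7,7-dimethoxybicyclo[2.2.1]hept-2-en-6-endo-yl]methanol
Conditions: LiBH4 (2.5 equiv), MeOH (2.5 equiv), Et2O–THF, 0 °C
Reagents that add atoms: none
Why: Reductive cleavage of an N-acyl oxazolidinone by borohydride takes place at the exocyclic imide carbonyl and leaves the silyl enol ether, ketal and alkenes alone; no stereocentre is touched and the auxiliary is recovered.

Step 8
Reactants: 13 the endo hydroxymethyl norbornene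
Product: 14 [1-allyl-3-(tert-butyldimethylsilyloxy)-5-exo-(3,4-dimethoxyphenyl)-7,7-dimethoxybicyclo[2.2.1]hept-2-en-6-endo-yl]methyl methanesulfonate
Conditions: MsCl, Et3N, CH2Cl2, 0 °C
Reagents that add atoms: methanesulfonyl chloride, CS(=O)(=O)Cl
Why: Sulfonylation of a primary alcohol under basic conditions is tolerated by the silyl enol ether and the ketal, and participation by the nucleophilic C2 would require a cyclobutane and is not expected.

Step 9
Reactants: 14 the endo mesyloxymethyl norbornene
Product: 15 tert-butyl{[1-allyl-5-exo-(3,4-dimethoxyphenyl)-7,7-dimethoxy-6-endo-methylbicyclo[2.2.1]hept-2-en-3-yl]oxy}dimethylsilane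
Conditions: LiEt3BH (3 equiv), THF, 0 → 50 °C; aq NaHCO3 work-up (non-oxidative)
Reagents that add atoms: none
Why: SN2 displacement of a primary sulfonate by Super-Hydride works even on β-branched carbons and is preferred to a radical deoxygenation, whose primary radical would be a 5-hexenyl radical towards the allyl group; C6 is untouched, so the methyl group stays endo.

Step 10
Reactants: 15 the norbornenyl TBS enol ether; 16 bromoform
Product: 18 5-allyl-3-bromo-7-exo-(3,4-dimethoxyphenyl)-8,8-dimethoxy-6-endo-methylbicyclo[3.2.1]oct-3-en-2-one, via dibromocyclopropane 17 (not isolated)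
Conditions: CHBr3 (1.3 equiv), KOt-Bu (1.5 equiv, in portions), pentane–toluene, −30 → 0 °C; then rt → 60 °C
Reagents that add atoms: bromoform, BrC(Br)Br
Why: Dibromocarbene, released from bromoform by α-elimination, adds in a concerted but asynchronous cheletropic [2+1] step to the C2=C3 enol ether of 15 (C4 and C2 of the final core) to give the silyloxy-dibromocyclopropane 17. The strain of the norbornane-fused cyclopropane and the push of the silyloxy oxygen then drive ionisation of the bromide cis to the ring carbons with disrotatory 2π-electrocyclic opening; this breaks the former C=C σ-bond and, after transfer of the silyl group to bromide, leaves the carbene carbon as C3(Br) between C4H and the new C2 carbonyl. The closest known reaction types are the dihalocarbene ring expansion of cyclic silyl enol ethers to 2-halo enones and the homologation of norbornenes to bicyclo[3.2.1]octenes. The three-membered ring closes by cycloaddition, and the six-membered ring C1–C2–C3–C4–C5–C8 arises by enlargement of the five-membered ring, not by cyclisation of a chain. The two cyclopropane stereocentres are transient and end as sp2 carbons, so the face of attack has no consequence and the four existing centres are untouched. The step needs chemoselectivity for the enol ether over the allyl C=C and the veratryl ring, which its much higher nucleophilicity towards a limited amount of the electrophilic carbene secures, and it needs a single enol ether regioisomer, which is given because the C=C was placed by the cycloaddition and the other α-carbon is a bridgehead.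

Step 11
Reactants: 18 the 3-bromo enone
Product: 19 5-allyl-7-exo-(3,4-dimethoxyphenyl)-3,8,8-trimethoxy-6-endo-methylbicyclo[3.2.1]oct-3-en-2-one
Conditions: CuI (20 mol%), 3,4,7,8-tetramethyl-1,10-phenanthroline (40 mol%), Cs2CO3 (2 equiv), MeOH–toluene, 90 °C, sealed tube
Reagents that add atoms: methanol, CO
Why: Ullmann-type copper-catalysed C(sp2)–O coupling of a vinylic bromide with methanol exchanges Br for OMe at C3 without positional change; 1,4-addition of methoxide is reversible and leads nowhere, C1–H cannot enolise, and the C8 ketal shields the latent 1,3-diketone from retro-Claisen cleavage.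

Step 12
Reactants: 19 the 3-methoxy enone ketal
Product: 20 Kadsurenin D, (1S,5S,6R,7R)-5-allyl-7-(3,4-dimethoxyphenyl)-3-methoxy-6-methylbicyclo[3.2.1]oct-3-ene-2,8-dione (aryl exo, methyl endo)
Conditions: 1 M aq HCl, THF, rt
Reagents that add atoms: water, O
Why: Acid hydrolysis of the dimethyl ketal through the C8 oxocarbenium ion frees the bridging ketone, while the α-methoxy enone is a deactivated enol ether and the C1 bridgehead cannot enolise (Bredt), so no stereocentre is at risk if the acid is kept mild.

Compound list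
1 | cyclopent-4-ene-1,3-dione | O=C1C=CC(=O)C1 | starting material
2 | 4,4-dimethoxycyclopent-2-en-1-one | O=C1C=CC(OC)(OC)C1 | intermediate
3 | allylmagnesium bromide | C=CC[Mg]Br | starting material
4 | (±)-[(3-allyl-4,4-dimethoxycyclopent-1-en-1-yl)oxy]trimethylsilane | C=CCC1C=C(O[Si](C)(C)C)CC1(OC)OC | intermediate
5 | 3-allyl-4,4-dimethoxycyclopent-2-en-1-one | C=CCC1=CC(=O)CC1(OC)OC | intermediate
6 | lithium 4-allyl-3,3-dimethoxycyclopenta-1,4-dien-1-olate (not isolated) | [Li+].C=CCC1=CC([O-])=CC1(OC)OC | intermediate
7 | tert-butyl[(4-allyl-3,3-dimethoxycyclopenta-1,4-dien-1-yl)oxy]dimethylsilane | C=CCC1=CC(O[Si](C)(C)C(C)(C)C)=CC1(OC)OC | intermediate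
8 | (E)-3,4-dimethoxycinnamic acid | COc1ccc(/C=C/C(=O)O)cc1OC | starting material
9 | (S)-4-benzyl-1,3-oxazolidin-2-one | O=C1N[C@@H](Cc2ccccc2)CO1 | starting material
10 | (E)-3,4-dimethoxycinnamic pivalic anhydride (not isolated) | COc1ccc(/C=C/C(=O)OC(=O)C(C)(C)C)cc1OC | intermediate
11 | (S)-4-benzyl-3-[(E)-3-(3,4-dimethoxyphenyl)prop-2-enoyl]-1,3-oxazolidin-2-one | COc1ccc(/C=C/C(=O)N2C(=O)OC[C@@H]2Cc2ccccc2)cc1OC | intermediate
12 | Diels–Alder imide (acyl endo, aryl exo) | C=CC[C@]12C=C(O[Si](C)(C)C(C)(C)C)[C@H](C1(OC)OC)[C@H](c1ccc(OC)c(OC)c1)[C@H]2C(=O)N1C(=O)OC[C@@H]1Cc1ccccc1 | intermediate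
13 | endo-6-hydroxymethyl norbornenyl TBS enol ether | C=CC[C@]12C=C(O[Si](C)(C)C(C)(C)C)[C@H](C1(OC)OC)[C@H](c1ccc(OC)c(OC)c1)[C@H]2CO | intermediate
14 | endo-6-mesyloxymethyl norbornenyl TBS enol ether | C=CC[C@]12C=C(O[Si](C)(C)C(C)(C)C)[C@H](C1(OC)OC)[C@H](c1ccc(OC)c(OC)c1)[C@H]2COS(C)(=O)=O | intermediate
15 | tert-butyl{[1-allyl-5-exo-(3,4-dimethoxyphenyl)-7,7-dimethoxy-6-endo-methylbicyclo[2.2.1]hept-2-en-3-yl]oxy}dimethylsilane | C=CC[C@]12C=C(O[Si](C)(C)C(C)(C)C)[C@H](C1(OC)OC)[C@H](c1ccc(OC)c(OC)c1)[C@H]2C | intermediate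
16 | bromoform | BrC(Br)Br | starting material
17 | 3,3-dibromo-2-silyloxytricyclo[3.2.1.0(2,4)]octane adduct, drawn as the exo adduct (the endo adduct would open to the same enone; not isolated) | C=CC[C@]12[C@@H]3C(Br)(Br)[C@]3(O[Si](C)(C)C(C)(C)C)[C@H](C1(OC)OC)[C@H](c1ccc(OC)c(OC)c1)[C@H]2C | intermediate
18 | 5-allyl-3-bromo-7-exo-(3,4-dimethoxyphenyl)-8,8-dimethoxy-6-endo-methylbicyclo[3.2.1]oct-3-en-2-one | C=CC[C@]12C=C(Br)C(=O)[C@H](C1(OC)OC)[C@H](c1ccc(OC)c(OC)c1)[C@H]2C | intermediate
19 | 5-allyl-7-exo-(3,4-dimethoxyphenyl)-3,8,8-trimethoxy-6-endo-methylbicyclo[3.2.1]oct-3-en-2-one | C=CC[C@]12C=C(OC)C(=O)[C@H](C1(OC)OC)[C@H](c1ccc(OC)c(OC)c1)[C@H]2C | intermediate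
20 | Kadsurenin D | C=CC[C@]12C=C(OC)C(=O)[C@H](C1=O)[C@H](c1ccc(OC)c(OC)c1)[C@H]2C | target

Total step count: 12. Longest linear sequence: 11 (steps 1–4 and 6–12, from cyclopent-4-ene-1,3-dione); step 5 is the convergent branch.

Steps most likely to fail

1. Step 10.
- What may go wrong: carbene transfer may be slow, because the enol ether double bond is shielded on its exo face by the syn methoxy group of the ketal and on its endo face by the C6 methyl group. The allyl alkene could then begin to compete.
- tert-Butoxide may also desilylate the cyclopropane before ionisation, which would divert the opening to the external bond.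
- Fallback: it sets out from 15 and returns at 19.
  - Furukawa–Simmons–Smith cyclopropanation (Et2Zn, CH2I2, CH2Cl2, 0 °C) uses a neutral and smaller carbenoid that prefers silyl enol ethers, and should give the silyloxycyclopropane F1.
  - Saegusa oxidative opening with FeCl3 in DMF should cleave the internal bond to the ring-enlarged 4-chloro ketone F2.
  - NaOAc in MeOH should eliminate HCl to the parent enone F3.
  - Weitz–Scheffer epoxidation (t-BuOOH, Triton B) should give the 3,4-epoxy ketone F4.
  - NaOMe in hot MeOH should open the epoxide at C3 next to the carbonyl and dehydrate to 19. Bromide 18 and step 11 are then bypassed.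

2. Step 6.
- What may go wrong: the strong aluminium Lewis acid may ionise the ketal or strip the silyl group, or it may stop the reaction at the Mukaiyama–Michael stage.
- It may also transfer an ethyl group to the imide, and the diene may dimerise faster than it meets the electron-rich cinnamoyl dienophile.
- Repulsion between the exo aryl group and the C7 methoxy groups may erode endo/exo and facial selectivity.
- Fallback: it sets out from 7 and 8 and returns at 13. The source of chirality is moved from the substrate to a mild catalytic Lewis acid.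
  - Acid 8 is converted by way of 10 with oxazolidin-2-one into the achiral imide F5.
  - F5 is combined with 7 under [Cu((R,R)-t-Bu-box)](SbF6)2 (10 mol%, CH2Cl2, −20 °C → rt). The (R,R) ligand antipode is predicted from the square-planar chelate model and is to be confirmed by correlation with 13. This should give the oxazolidinone adduct F6.
  - LiBH4 reduction of F6 should give 13.

3. Step 11.
- What may go wrong: reductive loss of bromine at copper, slow oxidative addition at the hindered C3, or consumption of the enone by irreversible follow-up of methoxide addition at 90 °C.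
- Fallback: it sets out from 18 and returns at 19. The oxygen is brought in through boron instead of by C–O coupling.
  - Miyaura alkenyl borylation (B2pin2, PdCl2(PPh3)2, PPh3, KOPh, toluene, 50 °C) should give the 3-boryl enone F7.
  - Oxidation with NaBO3·4H2O in THF–H2O should give the diosphenol F8.
  - O-methylation (MeI, K2CO3, acetone) should give 19.

Further compounds
F1 | step 10 | 2-(tert-butyldimethylsilyloxy)tricyclo[3.2.1.0(2,4)]octane derived from 15 (drawn exo) | C=CC[C@]12[C@@H]3C[C@]3(O[Si](C)(C)C(C)(C)C)[C@H](C1(OC)OC)[C@H](c1ccc(OC)c(OC)c1)[C@H]2C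
F2 | step 10 | 5-allyl-4-chloro-7-exo-(3,4-dimethoxyphenyl)-8,8-dimethoxy-6-endo-methylbicyclo[3.2.1]octan-2-one (C4 configuration open, lost on elimination) | C=CC[C@]12C(Cl)CC(=O)[C@H](C1(OC)OC)[C@H](c1ccc(OC)c(OC)c1)[C@H]2C
F3 | step 10 | 5-allyl-7-exo-(3,4-dimethoxyphenyl)-8,8-dimethoxy-6-endo-methylbicyclo[3.2.1]oct-3-en-2-one | C=CC[C@]12C=CC(=O)[C@H](C1(OC)OC)[C@H](c1ccc(OC)c(OC)c1)[C@H]2C
F4 | step 10 | 3,4-epoxide of F3 (epoxide face open, both faces converge on 19) | C=CC[C@]12C3OC3C(=O)[C@H](C1(OC)OC)[C@H](c1ccc(OC)c(OC)c1)[C@H]2C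
F5 | step 6 | 3-[(E)-3-(3,4-dimethoxyphenyl)prop-2-enoyl]-1,3-oxazolidin-2-one | COc1ccc(/C=C/C(=O)N2CCOC2=O)cc1OC
F6 | step 6 | 3-{[1-allyl-3-(tert-butyldimethylsilyloxy)-5-exo-(3,4-dimethoxyphenyl)-7,7-dimethoxybicyclo[2.2.1]hept-2-en-6-endo-yl]carbonyl}-1,3-oxazolidin-2-one | C=CC[C@]12C=C(O[Si](C)(C)C(C)(C)C)[C@H](C1(OC)OC)[C@H](c1ccc(OC)c(OC)c1)[C@H]2C(=O)N1CCOC1=O
F7 | step 11 | 5-allyl-7-exo-(3,4-dimethoxyphenyl)-8,8-dimethoxy-6-endo-methyl-3-(pinacolatoboryl)bicyclo[3.2.1]oct-3-en-2-one | C=CC[C@]12C=C(B3OC(C)(C)C(C)(C)O3)C(=O)[C@H](C1(OC)OC)[C@H](c1ccc(OC)c(OC)c1)[C@H]2C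
F8 | step 11 | 5-allyl-7-exo-(3,4-dimethoxyphenyl)-3-hydroxy-8,8-dimethoxy-6-endo-methylbicyclo[3.2.1]oct-3-en-2-one | C=CC[C@]12C=C(O)C(=O)[C@H](C1(OC)OC)[C@H](c1ccc(OC)c(OC)c1)[C@H]2C
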